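## Retrosynthetic overview
1. The target's C7/C8 trans-diol comes from a Δ7 cyclopentene by convex-face epoxidation and anti-opening at C8, assisted by the 10-OAc group. The C11 acyloxymethyl group is added last by Stille coupling on a C3=C4 enol triflate.
2. The cis-fused cyclopentene is closed by a Pd enolate allylation (C5–C6) onto the pyranone ring.
3. **Key bond:** C8–C9, formed by vinyl-radical conjugate addition to an Achmatowicz-derived 6-acyloxy pyranone. The radical adds anti to the axial C1 acyloxy group and so sets C9.
4. Ring order: the pyran ring first (Achmatowicz, then Pd DYKAT for C1), then the cyclopentene (radical C8–C9, then Pd C5–C6).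

Assumptions:
- (Z)-2-Bromobut-2-ene-1,4-diol is commercial (otherwise one step from 2-butyne-1,4-diol and HBr).
- The tributyltin unit of compound 13 is a removable carrier, so it is treated as a reagent; only its CH2 is incorporated.
- The (S,S)-Trost ligand is assumed to give the (S)-acylal 5.
- Iridoid numbering (C1–C11) is used throughout. "β face" means the face bearing H5/H9 (the convex face).

## Route

**Step 1**
Reactants: 1, furfuryl alcohol
Product: 2, 6-hydroxy-2H-pyran-3(6H)-one (racemic lactol)
Conditions: NBS, NaHCO3, NaOAc·3H2O, THF/H2O (4:1), 0 °C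
Reagents that add atoms: water (O)
Why: Achmatowicz ring expansion builds the pyran oxygen (O2), the C1 acetal carbon, the C9=C5 enone and the C4 ketone in one operation, and creates no fixed stereocentre.

**Step 2**
Reactants: 2
Product: 3, tert-butyl (5-oxo-5,6-dihydro-2H-pyran-2-yl) carbonate (α/β mixture)
Conditions: Boc2O, DMAP (cat.), CH2Cl2, −78 °C
Reagents that add atoms: di-tert-butyl dicarbonate, CC(C)(C)OC(=O)OC(=O)OC(C)(C)C
Why: O-acylation of the anomerising lactol gives an allylic anomeric carbonate that Pd(0) can ionise in the next step.

**Step 3**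
Reactants: 3; 4, isovaleric acid (3-methylbutanoic acid)
Product: 5, (2S)-5-oxo-5,6-dihydro-2H-pyran-2-yl 3-methylbutanoate
Conditions: Pd2(dba)3·CHCl3 (2.5 mol %), (S,S)-DACH-phenyl Trost ligand (7.5 mol %), CH2Cl2, 0 °C
Reagents that add atoms: none (isovalerate comes from 4)
Why: Proposed new method: Pd(0) ionises both anomers of 3 to a π-allyl (C1–C9–C5) whose enantiomers equilibrate, and isovalerate attacks C1 under ligand control (dynamic kinetic asymmetric transformation). This fixes C1. Closest known reactions: Trost DYKAT of Boc-pyranones with O-nucleophiles and of butadiene monoepoxide with carboxylic acids.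

**Step 4**
Reactants: 6, (2Z)-2-bromobut-2-ene-1,4-diol
Product: 7, (2Z)-2-bromobut-2-ene-1,4-diyl diacetate
Conditions: Ac2O, Et3N, DMAP, CH2Cl2, 0 °C
Reagents that add atoms: acetic anhydride, CC(=O)OC(C)=O
Why: Simple esterification. It supplies the C10 acetate of the target and the C6 allylic acetate that serves as a leaving group in Step 6.

**Step 5 (key radical step)**
Reactants: 5; 7
Product: 8, (2S)-3-[1,4-bis(acetyloxy)but-2-en-2-yl]-5-oxotetrahydro-2H-pyran-2-yl 3-methylbutanoate (C3 substituent trans to the 2-acyloxy group)
Conditions: (Me3Si)3SiH (1.3 equiv, syringe pump, 6 h), Et3B (0.2 equiv), air (cat.), benzene, 25 °C; 7 in 2-fold excess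
Reagents that add atoms: none (the silane supplies only H)
Why: Proposed new method: the silyl radical abstracts Br from 7 to give a nucleophilic vinyl σ-radical at C8. It adds to C9, the β-carbon of the enone, anti to the pseudo-axial C1 isovalerate, so C8 ends up trans to OIsoval; the α-keto radical at C5 is then quenched by H-transfer from the silane. Closest known reaction: Giese-type radical conjugate addition to cyclic enones and Achmatowicz pyranones.

**Step 6**
Reactants: 8
Product: 9, 10-acetoxy-1-isovaleryloxy-cyclopenta[c]pyran-4-one with a Δ7 double bond (iridoid numbering; cis-fused, 1-OIsoval trans to C8)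
Conditions: Pd(PPh3)4 (10 mol %), Cs2CO3, THF, 60 °C
Reagents that add atoms: none (AcOH is lost)
Why: Proposed new method: Pd(0) ionises the C6 allylic acetate. Reversible carbonate enolisation lets only the C5 enolate close the five-membered ring onto the π-allyl. The tether on C9 forces C5–C6 to form cis, so the ring fusion is cis and C5 is set. Closest known reaction: intramolecular Tsuji–Trost allylation of ketone enolates.

**Step 7**
Reactants: 9
Product: 10, the C3=C4 enol triflate of 9
Conditions: KHMDS (1.1 equiv), THF, −78 °C; then PhNTf2, −78 → 0 °C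
Reagents that add atoms: N-phenylbis(trifluoromethanesulfonimide), O=S(=O)(C(F)(F)F)N(c1ccccc1)S(=O)(=O)C(F)(F)F
Why: Kinetic deprotonation occurs at the less hindered α-alkoxy CH2 (C3), and the enolate is trapped as the enol triflate. This masks the future enol ether as an electron-poor alkene that survives the peracid in Step 8. No new stereocentre.

**Step 8**
Reactants: 10
Product: 11, 7β,8β-epoxide of 10
Conditions: mCPBA, NaHCO3, CH2Cl2, 0 °C
Reagents that add atoms: mCPBA, OOC(=O)c1cccc(Cl)c1 (delivers O)
Why: Prilezhaev epoxidation of the trisubstituted Δ7 alkene occurs from the convex β face, anti to the folded pyran ring. Both epoxide carbons are thereby set, with O on the β face; the enol triflate is untouched.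

**Step 9**
Reactants: 11
Product: 12, the 7β,8α-diol with 10-OAc and the 3,4-enol triflate
Conditions: TsOH·H2O (5 mol %), MeCN/H2O (20:1), 0 → 25 °C; then SiO2 chromatography (acyl equilibration)
Reagents that add atoms: water (O)
Why: Acid-catalysed opening of the epoxide at the tertiary C8–O bond is assisted by the 10-OAc carbonyl, which attacks C8 from the α face through a 1,3-dioxolan-2-ylium ion. This gives inversion at C8 (O α/down, C10 β/up). Water hydrolyses the ion and the acetyl settles on primary O10, leaving C8-OH. The C7–O bond is untouched, so C7 keeps its β oxygen, giving the trans-diol.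

**Step 10**
Reactants: 13, (iodomethyl)tributylstannane; 4
Product: 14, (isovaleryloxymethyl)tributylstannane
Conditions: Cs2CO3, DMF, 25 °C
Reagents that add atoms: none (isovalerate comes from 4)
Why: SN2 displacement of iodide by carboxylate gives the Stille partner that carries the C11–OIsoval unit.

**Step 11**
Reactants: 12; 14
Product: 15, target
Conditions: Pd(PPh3)4 (10 mol %), CuCl (2 equiv), LiCl (3 equiv), DMSO, 50 °C
Reagents that add atoms: none (the CH2OIsoval group comes from 14)
Why: Proposed new method: oxidative addition into the vinyl triflate followed by Cu-assisted transmetalation of the α-acyloxymethyl group installs C11 and regenerates the C3=C4 enol ether with the free diol intact. Closest known reaction: Cu-promoted Stille coupling of α-heteroatom-substituted methylstannanes with vinyl triflates.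

## Compound list
1 | furfuryl alcohol | OCc1ccco1 | starting material
2 | 6-hydroxy-2H-pyran-3(6H)-one | O=C1COC(O)C=C1 | intermediate
3 | tert-butyl (5-oxo-5,6-dihydro-2H-pyran-2-yl) carbonate | O=C1COC(OC(=O)OC(C)(C)C)C=C1 | intermediate
4 | isovaleric acid | CC(C)CC(=O)O | starting material
5 | (2S)-5-oxo-5,6-dihydro-2H-pyran-2-yl 3-methylbutanoate | O=C1CO[C@@H](OC(=O)CC(C)C)C=C1 | intermediate
6 | (2Z)-2-bromobut-2-ene-1,4-diol | OC/C(Br)=C/CO | starting material
7 | (2Z)-2-bromobut-2-ene-1,4-diyl diacetate | CC(=O)OC/C(Br)=C/COC(C)=O | intermediate
8 | Giese adduct (C8–C9 bond formed; alkene geometry undefined) | O=C1CO[C@@H](OC(=O)CC(C)C)[C@H](C(COC(C)=O)=CCOC(C)=O)C1 | intermediate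
9 | Δ7 bicyclic 4-ketone | CC(=O)OCC1=CC[C@@H]2C(=O)CO[C@@H](OC(=O)CC(C)C)[C@H]12 | intermediate
10 | enol triflate | CC(=O)OCC1=CC[C@@H]2C(OS(=O)(=O)C(F)(F)F)=CO[C@@H](OC(=O)CC(C)C)[C@H]12 | intermediate
11 | 7β,8β-epoxide | CC(=O)OC[C@@]12[C@H]3[C@H](OC(=O)CC(C)C)OC=C(OS(=O)(=O)C(F)(F)F)[C@H]3C[C@@H]1O2 | intermediate
12 | 7β,8α-diol enol triflate | CC(=O)OC[C@]1(O)[C@H]2[C@H](OC(=O)CC(C)C)OC=C(OS(=O)(=O)C(F)(F)F)[C@H]2C[C@@H]1O | intermediate
13 | (iodomethyl)tributylstannane | CCCC[Sn](CCCC)(CCCC)CI | starting material (carrier reagent)
14 | (isovaleryloxymethyl)tributylstannane | CCCC[Sn](CCCC)(CCCC)COC(=O)CC(C)C | intermediate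
15 | target (CID42638123) | CC(=O)OC[C@]1(O)[C@H]2[C@H](OC(=O)CC(C)C)OC=C(COC(=O)CC(C)C)[C@H]2C[C@@H]1O | target

## Totals
- Total steps: 11.
- Longest linear sequence: 9 (Steps 1, 2, 3, 5, 6, 7, 8, 9, 11).

## Three steps most likely to fail
1. **Step 5 (vinyl-radical conjugate addition).** The vinyl radical may be reduced directly by the silane, or the β-acetoxy group may migrate (1,2-acyloxy shift).
   - Fallback: an ionic conjugate addition of the corresponding vinyl-cuprate (via Br/Mg exchange of 7 and CuBr·SMe2/TMSCl) to enone 5.
2. **Step 6 (Pd cyclopentene closure).** Closing the ring by attack at the remote allyl terminus may not compete, and enolisation may go to C3 instead of C5.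
   - Fallback: replace the C6 acetate of 7 by a bromide and close the ring by KHMDS-mediated intramolecular SN2 alkylation.
3. **Step 11 (Stille with the acyloxymethylstannane).** Transmetalation of the α-acyloxymethyl group may be slow, or the product may lose its acyl groups.
   - Fallback: Pd/CO/Bu3SnH formylation of the triflate to the C11 aldehyde, then Luche reduction and selective isovaleroylation of the primary allylic alcohol.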